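**Retrosynthetic overview**

1. Target 15 ⇐ dienol 14 by hydroxyl-directed epoxidation: the oxirane C–C bond (ring C1–C2) and the ring alkene (C3=C4) of the target are read as the two C=C bonds of a cisoid cyclohexa-1,3-diene.
2. Enabling feature: in the six-membered carbocycle the diene termini C1 (bearing the CH2O arm) and C4 each sit next to an oxygenated stereocentre (C6 and C5), so they are the ketone and aldehyde carbons of an open-chain D-threo 4-oxopentanal, while C2–C3 is an unsubstituted two-carbon unit.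
3. Diene 11 ⇐ keto-aldehyde 6 + bis-phosphonium salt 7 by a one-pot double Wittig [4+2] annulation that makes both ring C=C bonds and closes the only carbocycle.
4. 6 ⇐ organocatalytic syn-aldol of bis-silylated dihydroxyacetone 1 with (benzyloxy)acetaldehyde 2, which sets both carbinol stereocentres; silyl ethers of graded lability (C5–OTES, primary C7–OTBS, hindered C6–OTBS) let both benzoates go on before the C6 hydroxyl is freed to steer the epoxidation.
5. Ring order: carbocycle (step 5), then oxirane (step 9).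

Key step: step 5

Remark on the chemistry (assumption): the sense of induction in step 1 is taken from the hydrogen-bonded (Z)-enamine model, by which the D-configured threonine catalyst should give the (3S,4R) syn-adduct 3; the L-catalyst would give its mirror image.

**Route**

Step 1
Reactants: 1 1,3-bis[(tert-butyldimethylsilyl)oxy]propan-2-one; 2 (benzyloxy)acetaldehyde
Product: 3 (3S,4R)-5-(benzyloxy)-1,3-bis[(tert-butyldimethylsilyl)oxy]-4-hydroxypentan-2-one
Conditions: O-tert-butyl-D-threonine (20 mol %), 5-methyl-1H-tetrazole (10 mol %), NMP, H2O (3 vol %), 4 °C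
Reagents that add atoms: none
Why: Primary-amine catalysis gives the hydrogen-bonded (Z)-enamine of the silyloxy ketone, whose carboxylic-acid-directed addition to the aldehyde (direct asymmetric syn-aldol reaction) should set both stereocentres, C3 (S) and C4 (R), under catalyst control.

Step 2
Reactants: 3 (3S,4R)-5-(benzyloxy)-1,3-bis[(tert-butyldimethylsilyl)oxy]-4-hydroxypentan-2-one
Product: 4 (3S,4R)-5-(benzyloxy)-1,3-bis[(tert-butyldimethylsilyl)oxy]-4-[(triethylsilyl)oxy]pentan-2-one
Conditions: Et3SiCl, imidazole, DMF, 0 °C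
Reagents that add atoms: chlorotriethylsilane, CC[Si](Cl)(CC)CC
Why: Silyl ether formation on the only free hydroxyl under weakly basic conditions should outpace retro-aldol cleavage and touches no stereocentre.

Step 3
Reactants: 4 (3S,4R)-5-(benzyloxy)-1,3-bis[(tert-butyldimethylsilyl)oxy]-4-[(triethylsilyl)oxy]pentan-2-one
Product: 5 (3S,4R)-1,3-bis[(tert-butyldimethylsilyl)oxy]-5-hydroxy-4-[(triethylsilyl)oxy]pentan-2-one (in equilibrium with its five-membered hemiketal)
Conditions: H2 (1 atm), Pd/C, EtOAc, rt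
Reagents that add atoms: none
Why: Catalytic hydrogenolysis of the benzyl ether in a neutral aprotic solvent should leave the three silyl ethers and the ketone intact.

Step 4
Reactants: 5 (3S,4R)-1,3-bis[(tert-butyldimethylsilyl)oxy]-5-hydroxy-4-[(triethylsilyl)oxy]pentan-2-one
Product: 6 (2S,3S)-3,5-bis[(tert-butyldimethylsilyl)oxy]-4-oxo-2-[(triethylsilyl)oxy]pentanal
Conditions: Dess–Martin periodinane, pyridine, CH2Cl2, 0 °C to rt
Reagents that add atoms: none
Why: Dess–Martin oxidation should act on the open hydroxy-ketone form under buffered, non-epimerising conditions and give the α-silyloxy aldehyde without β-elimination; the aldehyde is used crude.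

Step 5
Reactants: 6 (2S,3S)-3,5-bis[(tert-butyldimethylsilyl)oxy]-4-oxo-2-[(triethylsilyl)oxy]pentanal; 7 ethane-1,2-diylbis(triphenylphosphonium) dibromide
Product: 11 tert-butyl({(5R,6R)-6-[(tert-butyldimethylsilyl)oxy]-5-[(triethylsilyl)oxy]cyclohexa-1,3-dien-1-yl}methoxy)dimethylsilane, via β-phosphonio ylide 8 (not isolated), via Z-allylphosphonium bromide 9 (not isolated), via allylic ylide 10 (not isolated)
Conditions: 7, KN(SiMe3)2 (1 equiv), THF, −78 °C; then 6, −78 to −20 °C; then KN(SiMe3)2 (1 equiv), −78 °C to rt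
Reagents that add atoms: none
Why: Proposed new method: one equivalent of KN(SiMe3)2 turns 7 into the β-phosphonio ylide 8 (which may fragment reversibly to vinyltriphenylphosphonium and PPh3 but is drained by the carbonyl trap), 8 olefinates the aldehyde of 6 to the (Z)-allylphosphonium salt 9, and the second equivalent of base gives the allylic ylide 10, which closes the ring by intramolecular Wittig olefination of the ketone, so that each half is an ordinary Wittig reaction driven by formation of a P=O bond. The closest known reaction types are the double Wittig annulation of dialdehydes with bis-ylides, the vinylphosphonium annulation (conjugate addition followed by intramolecular Wittig reaction) and the cyclohexa-1,3-diene synthesis by intramolecular Wittig reaction of allylic ylides; new here is their combination on an enolisable, α-oxygenated aliphatic keto-aldehyde. The six-membered carbocycle is closed by 6-exo-trig attack of the ylide carbon on the ketone and cycloreversion of the oxaphosphetane, and the ring admits only the cis geometry at both new C=C bonds. No stereocentre is created; the two silyloxy-bearing stereocentres of 6 are only carried through, which relies on carbonyl addition of the ylides being faster than enolisation at low temperature. The step needs aldehyde-before-ketone chemoselectivity, secured by the higher electrophilicity of the α-silyloxy aldehyde, and Z geometry in 9, secured by the non-stabilised ylide under lithium-free conditions and backed by E/Z equilibration of the delocalised ylide 10, of which only the Z form can cyclise. It also needs the allylic ylide not to expel the oxygen on ring C5 by 1,4-elimination, which is why that oxygen is carried as a silyl ether and not as the benzoate of the target.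

Step 6
Reactants: 11 tert-butyl({(5R,6R)-6-[(tert-butyldimethylsilyl)oxy]-5-[(triethylsilyl)oxy]cyclohexa-1,3-dien-1-yl}methoxy)dimethylsilane
Product: 12 (1R,6R)-6-[(tert-butyldimethylsilyl)oxy]-5-(hydroxymethyl)cyclohexa-2,4-dien-1-ol
Conditions: HF·pyridine, pyridine, THF, 0 °C
Reagents that add atoms: none
Why: Fluoride-mediated desilylation discriminates by steric access, so the triethylsilyl ether and the primary TBS ether should cleave well before the secondary TBS ether flanked by two substituted ring carbons, and the pyridine buffer guards the dienol against acid-promoted aromatisation.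

Step 7
Reactants: 12 (1R,6R)-6-[(tert-butyldimethylsilyl)oxy]-5-(hydroxymethyl)cyclohexa-2,4-dien-1-ol
Product: 13 [(5R,6R)-5-(benzoyloxy)-6-[(tert-butyldimethylsilyl)oxy]cyclohexa-1,3-dien-1-yl]methyl benzoate
Conditions: BzCl, pyridine, DMAP (cat.), CH2Cl2, 0 °C
Reagents that add atoms: benzoyl chloride, O=C(Cl)c1ccccc1
Why: DMAP-catalysed acylation of the only two free hydroxyls installs both benzoates of the target with retention at the ring carbinol carbon.

Step 8
Reactants: 13 [(5R,6R)-5-(benzoyloxy)-6-[(tert-butyldimethylsilyl)oxy]cyclohexa-1,3-dien-1-yl]methyl benzoate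
Product: 14 [(5R,6R)-5-(benzoyloxy)-6-hydroxycyclohexa-1,3-dien-1-yl]methyl benzoate
Conditions: HF·pyridine, THF, 0 °C to rt
Reagents that add atoms: none
Why: HF·pyridine removes the remaining hindered TBS ether under non-basic conditions, so no benzoyl migration onto the liberated hydroxyl is expected.

Step 9
Reactants: 14 [(5R,6R)-5-(benzoyloxy)-6-hydroxycyclohexa-1,3-dien-1-yl]methyl benzoate
Product: 15 [(1S,2S,3R,6R)-3-(benzoyloxy)-2-hydroxy-7-oxabicyclo[4.1.0]hept-4-en-1-yl]methyl benzoate
Conditions: VO(acac)2 (cat.), tBuOOH, CH2Cl2, 0 °C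
Reagents that add atoms: tert-butyl hydroperoxide, CC(C)(C)OO
Why: Vanadium-catalysed hydroxyl-directed epoxidation delivers oxygen from the metal-bound allylic alkoxide to the adjacent trisubstituted C=C bond on the face of the hydroxyl, which should set both oxirane stereocentres cis to that hydroxyl and leave the other ring alkene (only homoallylic to the hydroxyl) untouched.

**Compound list**

1 | 1,3-bis[(tert-butyldimethylsilyl)oxy]propan-2-one | CC(C)(C)[Si](C)(C)OCC(=O)CO[Si](C)(C)C(C)(C)C | starting material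
2 | (benzyloxy)acetaldehyde | O=CCOCc1ccccc1 | starting material
3 | (3S,4R)-5-(benzyloxy)-1,3-bis[(tert-butyldimethylsilyl)oxy]-4-hydroxypentan-2-one | CC(C)(C)[Si](C)(C)OCC(=O)[C@@H](O[Si](C)(C)C(C)(C)C)[C@H](O)COCc1ccccc1 | intermediate
4 | (3S,4R)-5-(benzyloxy)-1,3-bis[(tert-butyldimethylsilyl)oxy]-4-[(triethylsilyl)oxy]pentan-2-one | CC(C)(C)[Si](C)(C)OCC(=O)[C@@H](O[Si](C)(C)C(C)(C)C)[C@H](O[Si](CC)(CC)CC)COCc1ccccc1 | intermediate
5 | (3S,4R)-1,3-bis[(tert-butyldimethylsilyl)oxy]-5-hydroxy-4-[(triethylsilyl)oxy]pentan-2-one | CC(C)(C)[Si](C)(C)OCC(=O)[C@@H](O[Si](C)(C)C(C)(C)C)[C@H](O[Si](CC)(CC)CC)CO | intermediate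
6 | (2S,3S)-3,5-bis[(tert-butyldimethylsilyl)oxy]-4-oxo-2-[(triethylsilyl)oxy]pentanal | CC(C)(C)[Si](C)(C)OCC(=O)[C@@H](O[Si](C)(C)C(C)(C)C)[C@H](O[Si](CC)(CC)CC)C=O | intermediate
7 | ethane-1,2-diylbis(triphenylphosphonium) dibromide | [Br-].[Br-].c1ccc(cc1)[P+](CC[P+](c1ccccc1)(c1ccccc1)c1ccccc1)(c1ccccc1)c1ccccc1 | starting material
8 | triphenyl[2-(triphenylphosphoranylidene)ethyl]phosphonium bromide | [Br-].c1ccc(cc1)P(=CC[P+](c1ccccc1)(c1ccccc1)c1ccccc1)(c1ccccc1)c1ccccc1 | intermediate
9 | [(2Z,4R,5S)-5,7-bis[(tert-butyldimethylsilyl)oxy]-6-oxo-4-[(triethylsilyl)oxy]hept-2-en-1-yl]triphenylphosphonium bromide | [Br-].CC(C)(C)[Si](C)(C)OCC(=O)[C@@H](O[Si](C)(C)C(C)(C)C)[C@H](O[Si](CC)(CC)CC)/C=C\C[P+](c1ccccc1)(c1ccccc1)c1ccccc1 | intermediate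
10 | (3S,4R,5Z)-1,3-bis[(tert-butyldimethylsilyl)oxy]-4-[(triethylsilyl)oxy]-7-(triphenylphosphoranylidene)hept-5-en-2-one | CC(C)(C)[Si](C)(C)OCC(=O)[C@@H](O[Si](C)(C)C(C)(C)C)[C@H](O[Si](CC)(CC)CC)/C=C\C=P(c1ccccc1)(c1ccccc1)c1ccccc1 | intermediate
11 | tert-butyl({(5R,6R)-6-[(tert-butyldimethylsilyl)oxy]-5-[(triethylsilyl)oxy]cyclohexa-1,3-dien-1-yl}methoxy)dimethylsilane | CC(C)(C)[Si](C)(C)OCC1=CC=C[C@@H](O[Si](CC)(CC)CC)[C@@H]1O[Si](C)(C)C(C)(C)C | intermediate
12 | (1R,6R)-6-[(tert-butyldimethylsilyl)oxy]-5-(hydroxymethyl)cyclohexa-2,4-dien-1-ol | OCC1=CC=C[C@@H](O)[C@@H]1O[Si](C)(C)C(C)(C)C | intermediate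
13 | [(5R,6R)-5-(benzoyloxy)-6-[(tert-butyldimethylsilyl)oxy]cyclohexa-1,3-dien-1-yl]methyl benzoate | O=C(OCC1=CC=C[C@@H](OC(=O)c2ccccc2)[C@@H]1O[Si](C)(C)C(C)(C)C)c1ccccc1 | intermediate
14 | [(5R,6R)-5-(benzoyloxy)-6-hydroxycyclohexa-1,3-dien-1-yl]methyl benzoate | O=C(OCC1=CC=C[C@@H](OC(=O)c2ccccc2)[C@@H]1O)c1ccccc1 | intermediate
15 | [(1S,2S,3R,6R)-3-(benzoyloxy)-2-hydroxy-7-oxabicyclo[4.1.0]hept-4-en-1-yl]methyl benzoate | O=C(OC[C@@]12O[C@@H]1C=C[C@@H](OC(=O)c1ccccc1)[C@@H]2O)c1ccccc1 | target

**Count and risks**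

Total step count: 9. Longest linear sequence: 9 steps (1 or 2 to 15).

Steps most likely to fail:

1. Step 5 (the proposed method). What may go wrong:
   - loss of ylide 8 by β-elimination of PPh3 without recapture;
   - E-selective first olefination giving an allylic salt that cannot close;
   - 1,4-elimination of silanolate from the allylic ylide;
   - enolisation or epimerisation of 6 by the basic ylides.

   Fallback by known chemistry, setting out from 6 and coming back at 11: aldehyde-selective Wittig methylenation of 6 (Ph3P=CH2, THF, −78 °C) should give (3S,4R)-1,3-bis[(tert-butyldimethylsilyl)oxy]-4-[(triethylsilyl)oxy]hex-5-en-2-one F1. Addition of allylmagnesium bromide to its ketone should give (5S,6R)-4-{[(tert-butyldimethylsilyl)oxy]methyl}-5-[(tert-butyldimethylsilyl)oxy]-6-[(triethylsilyl)oxy]octa-1,7-dien-4-ol F2 as a mixture of carbinol epimers, which does not matter. Ring-closing metathesis with the second-generation Grubbs catalyst should give (5R,6S)-1-{[(tert-butyldimethylsilyl)oxy]methyl}-6-[(tert-butyldimethylsilyl)oxy]-5-[(triethylsilyl)oxy]cyclohex-3-en-1-ol F3. Dehydration of the tertiary alcohol with the Burgess reagent toward the allylic CH2 should then give the conjugated diene 11.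

2. Step 1. What may go wrong: insufficient syn/anti or enantiofacial control with this unbranched α-alkoxy aldehyde, or slow turnover through self-condensation of the aldehyde.

   Fallback with auxiliary control, setting out from 2 and coming back at 3: (S)-4-benzyl-3-{[(tert-butyldimethylsilyl)oxy]acetyl}-1,3-oxazolidin-2-one F4 is made from (S)-4-benzyl-1,3-oxazolidin-2-one and [(tert-butyldimethylsilyl)oxy]acetyl chloride. It is enolised with Bu2BOTf and iPr2NEt and added to 2 in an Evans syn-aldol reaction, which should give (S)-4-benzyl-3-[(2S,3R)-4-(benzyloxy)-2-[(tert-butyldimethylsilyl)oxy]-3-hydroxybutanoyl]-1,3-oxazolidin-2-one F5. Transamidation with AlMe3 and MeNHOMe·HCl should give the Weinreb amide (2S,3R)-4-(benzyloxy)-2-[(tert-butyldimethylsilyl)oxy]-3-hydroxy-N-methoxy-N-methylbutanamide F6. Excess [(tert-butyldimethylsilyl)oxy]methyllithium (from the tributylstannane and nBuLi) should convert F6 into ketone 3.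

3. Step 6. What may go wrong: incomplete discrimination among the three silyl ethers (early loss of the ring C6 silyl group or a surviving primary TBS ether), or acid-triggered aromatisation of the dienol.

   Fallback by ring-size-controlled acetal differentiation, setting out from 11 and coming back at 14: global desilylation with Bu4NF in THF should give (1R,2R)-3-(hydroxymethyl)cyclohexa-3,5-diene-1,2-diol F7. With 2,2-dimethoxypropane and pyridinium p-toluenesulfonate only the 1,3-related primary and adjacent secondary hydroxyls can bridge (the trans-1,2-diol cannot), which should give (8R,8aR)-2,2-dimethyl-8,8a-dihydro-4H-1,3-benzodioxin-8-ol F8. Benzoylation (BzCl, pyridine) should give (8R,8aR)-2,2-dimethyl-8,8a-dihydro-4H-1,3-benzodioxin-8-yl benzoate F9. Mild hydrolysis (AcOH, H2O, THF) should give (1R,6R)-6-hydroxy-5-(hydroxymethyl)cyclohexa-2,4-dien-1-yl benzoate F10. Primary-selective benzoylation (BzCl, 2,4,6-collidine, CH2Cl2, −40 °C) should then give 14.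

Further compounds
F1 | step 5 | (3S,4R)-1,3-bis[(tert-butyldimethylsilyl)oxy]-4-[(triethylsilyl)oxy]hex-5-en-2-one | CC(C)(C)[Si](C)(C)OCC(=O)[C@@H](O[Si](C)(C)C(C)(C)C)[C@H](O[Si](CC)(CC)CC)C=C
F2 | step 5 | (5S,6R)-4-{[(tert-butyldimethylsilyl)oxy]methyl}-5-[(tert-butyldimethylsilyl)oxy]-6-[(triethylsilyl)oxy]octa-1,7-dien-4-ol (carbinol epimers) | CC(C)(C)[Si](C)(C)OCC(O)(CC=C)[C@@H](O[Si](C)(C)C(C)(C)C)[C@H](O[Si](CC)(CC)CC)C=C
F3 | step 5 | (5R,6S)-1-{[(tert-butyldimethylsilyl)oxy]methyl}-6-[(tert-butyldimethylsilyl)oxy]-5-[(triethylsilyl)oxy]cyclohex-3-en-1-ol (carbinol epimers) | CC(C)(C)[Si](C)(C)OCC1(O)CC=C[C@@H](O[Si](CC)(CC)CC)[C@@H]1O[Si](C)(C)C(C)(C)C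
F4 | step 1 | (S)-4-benzyl-3-{[(tert-butyldimethylsilyl)oxy]acetyl}-1,3-oxazolidin-2-one | O=C1OC[C@H](Cc2ccccc2)N1C(=O)CO[Si](C)(C)C(C)(C)C
F5 | step 1 | (S)-4-benzyl-3-[(2S,3R)-4-(benzyloxy)-2-[(tert-butyldimethylsilyl)oxy]-3-hydroxybutanoyl]-1,3-oxazolidin-2-one | O=C1OC[C@H](Cc2ccccc2)N1C(=O)[C@@H](O[Si](C)(C)C(C)(C)C)[C@H](O)COCc1ccccc1
F6 | step 1 | (2S,3R)-4-(benzyloxy)-2-[(tert-butyldimethylsilyl)oxy]-3-hydroxy-N-methoxy-N-methylbutanamide | CON(C)C(=O)[C@@H](O[Si](C)(C)C(C)(C)C)[C@H](O)COCc1ccccc1
F7 | step 6 | (1R,2R)-3-(hydroxymethyl)cyclohexa-3,5-diene-1,2-diol | OCC1=CC=C[C@@H](O)[C@@H]1O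
F8 | step 6 | (8R,8aR)-2,2-dimethyl-8,8a-dihydro-4H-1,3-benzodioxin-8-ol | CC1(C)OCC2=CC=C[C@@H](O)[C@@H]2O1
F9 | step 6 | (8R,8aR)-2,2-dimethyl-8,8a-dihydro-4H-1,3-benzodioxin-8-yl benzoate | CC1(C)OCC2=CC=C[C@@H](OC(=O)c3ccccc3)[C@@H]2O1
F10 | step 6 | (1R,6R)-6-hydroxy-5-(hydroxymethyl)cyclohexa-2,4-dien-1-yl benzoate | OCC1=CC=C[C@@H](OC(=O)c2ccccc2)[C@@H]1O
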